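## Retrosynthetic overview

1. Target 20 ⇐ Pd‑mediated removal of two catechol allyl ethers from 19.
2. 19 ⇐ ring B closed last: cationic C1–C8 bond formation from the spiro tertiary alcohol 18 (bicyclo[3.3.1] core formed on a pre‑existing spirocycle).
3. 18 ⇐ ester 16 by C7 prenylation and double methyl addition; 16 ⇐ aromatic acylphloroglucinol 14 by an enantioselective dearomatising Michael addition–lactonisation that closes the seven‑membered ring C and sets C5 and C6 (key step).
4. 14 ⇐ arene 6 (phloroglucinol + protected protocatechuonitrile, then C‑prenylation) + aldehyde 13 (2‑methylcyclohexenone: asymmetric conjugate addition/methylation, ring cleavage, Wittig).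
5. Ring order: aromatic ring (future ring A) → ring C (spiro, aromaticity broken) → ring B.

Assumption 1: the target is taken exactly as the SMILES given; atoms keep the target's numbering throughout (C1 prenyl bridgehead, C2–C4 acyl‑triketone, C5 bridgehead, C6/C7/C8 bridge, C9 bridging carbonyl, ring C = C5–C10H2–C11Me2–C12H(isopropenyl)–C13H2–C14H2–C6), which gives 1S,5S,6S,7S,12S for the drawn tautomer.
Assumption 2: the sense of induction of the chiral catalyst of step 9 is taken from its usual model; if found opposite, the commercial antipode is used and nothing else changes. In step 4 whichever of the two commercial ligand antipodes delivers the drawn enantiomer is taken.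

## Route

Step 1
Reactants: 1 3,4-dihydroxybenzonitrile
Product: 2 3,4-bis(prop-2-en-1-yloxy)benzonitrile
Conditions: allyl bromide (2.4 equiv), K2CO3, DMF, 60 °C
Reagents that add atoms: allyl bromide, C=CCBr
Why: Williamson etherification protects the catechol as allyl ethers, which survive acid, base and organometallics and are removed under neutral Pd conditions at the end.

Step 2
Reactants: 2 3,4-bis(prop-2-en-1-yloxy)benzonitrile; 3 phloroglucinol
Product: 5 [3,4-bis(prop-2-en-1-yloxy)phenyl](2,4,6-trihydroxyphenyl)methanone, via ketiminium chloride 4 (not isolated)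
Conditions: ZnCl2 (20 mol %), HCl (g), Et2O, 0 °C; then H2O, 90 °C
Reagents that add atoms: water, O
Why: Hoesch acylation of the very electron‑rich phloroglucinol by the nitrile gives the ketiminium salt, whose hydrolysis gives the benzophenone without a strong Lewis acid that would cleave the allyl ethers.

Step 3
Reactants: 5 [3,4-bis(prop-2-en-1-yloxy)phenyl](2,4,6-trihydroxyphenyl)methanone
Product: 6 [3,4-bis(prop-2-en-1-yloxy)phenyl][2,4,6-trihydroxy-3-(3-methylbut-2-en-1-yl)phenyl]methanone
Conditions: prenyl bromide (1.0 equiv), KOH (1.0 equiv), H2O, 0 °C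
Reagents that add atoms: prenyl bromide, CC(C)=CCBr
Why: aqueous base‑mediated C‑alkylation of the acylphloroglucinol anion gives the mono‑C‑prenyl compound (the two free ring positions are equivalent; the bis‑prenyl by‑product is separated).

Step 4
Reactants: 7 2-methylcyclohex-2-en-1-one
Product: 9 (3S)-2,2-dimethyl-3-(prop-1-en-2-yl)cyclohexan-1-one, via bromomagnesium enolate 8 (not isolated)
Conditions: isopropenylMgBr (1.3 equiv), CuBr·SMe2 (5 mol %), 1-[2-(diphenylphosphino)ferrocenyl]ethyldicyclohexylphosphine (Josiphos, 6 mol %, whichever antipode gives (3S)-9), t-BuOMe, −78 °C; then MeI (5 equiv), DMPU, −78 → 0 °C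
Reagents that add atoms: isopropenylmagnesium bromide, C=C(C)[Mg]Br; iodomethane, CI
Why: Proposed new method: copper‑catalysed asymmetric conjugate addition of the alkenyl Grignard reagent, in which the chiral Cu–diphosphine complex delivers isopropenyl to one enone face (sets the future C12 as S), followed by C‑methylation of the regiodefined enolate at the more substituted α‑carbon; the closest known reactions are Cu/ferrocenyl‑diphosphine Grignard conjugate additions to cyclohexenones and tandem conjugate addition–enolate alkylation of 2‑methylcyclohexenone.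

Step 5
Reactants: 9 (3S)-2,2-dimethyl-3-(prop-1-en-2-yl)cyclohexan-1-one
Product: 10 (3S)-6-hydroxy-2,2-dimethyl-3-(prop-1-en-2-yl)cyclohexan-1-one (both C6 epimers)
Conditions: KHMDS (1.1 equiv), THF, −78 °C; Davis oxaziridine (1.2 equiv)
Reagents that add atoms: 3-phenyl-2-(phenylsulfonyl)oxaziridine, O=S(=O)(c1ccccc1)N1OC1c1ccccc1
Why: Davis enolate hydroxylation is regiospecific because only C6 is enolisable, and the electrophilic oxygen donor leaves the isopropenyl group untouched.

Step 6
Reactants: 10 (3S)-6-hydroxy-2,2-dimethyl-3-(prop-1-en-2-yl)cyclohexan-1-one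
Product: 12 (3S)-2,2-dimethyl-3-(prop-1-en-2-yl)hexanedial, via diol 11 (not isolated)
Conditions: NaBH4, MeOH, 0 °C; then NaIO4, THF/H2O, 23 °C
Reagents that add atoms: none
Why: ketone reduction then Malaprade glycol cleavage opens the ring between the carbonyl carbon (future C10) and C6's precursor, giving a hindered neopentyl aldehyde and an unhindered aldehyde without touching the stereocentre.

Step 7
Reactants: 12 (3S)-2,2-dimethyl-3-(prop-1-en-2-yl)hexanedial
Product: 13 4-nitrophenyl (2E,6S)-7,7-dimethyl-8-oxo-6-(prop-1-en-2-yl)oct-2-enoate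
Conditions: Ph3P=C=C=O (1.05 equiv), 4-nitrophenol (1.05 equiv), THF, 23 °C, 1 h; then 12, 23 °C
Reagents that add atoms: (triphenylphosphoranylidene)ketene, O=C=C=P(c1ccccc1)(c1ccccc1)c1ccccc1; 4-nitrophenol, Oc1ccc(cc1)[N+](=O)[O-]
Why: the Bestmann ylide adds the phenol to give a stabilised ester ylide whose E‑selective Wittig reaction takes only the unhindered aldehyde under neutral conditions (no aldol between the two aldehydes), leaving the α‑quaternary aldehyde free.

Step 8
Reactants: 6 [3,4-bis(prop-2-en-1-yloxy)phenyl][2,4,6-trihydroxy-3-(3-methylbut-2-en-1-yl)phenyl]methanone; 13 4-nitrophenyl (2E,6S)-7,7-dimethyl-8-oxo-6-(prop-1-en-2-yl)oct-2-enoate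
Product: 14 4-nitrophenyl (2E,6S)-8-{3-[3,4-bis(prop-2-en-1-yloxy)benzoyl]-2,4,6-trihydroxy-5-(3-methylbut-2-en-1-yl)phenyl}-7,7-dimethyl-6-(prop-1-en-2-yl)oct-2-enoate
Conditions: Hantzsch ester (1.3 equiv), (PhO)2PO2H (20 mol %), 4 Å MS, ClCH2CH2Cl, 50 °C
Reagents that add atoms: none
Why: acid‑catalysed Friedel–Crafts hydroxyalkylation at the only free ring carbon gives an ortho‑quinone methide that is reduced in situ by Hantzsch ester transfer hydrogenation (reductive alkylation), forming the neopentyl C5–C10 bond that SN2 chemistry cannot make; the non‑enolisable aldehyde has no competing aldol path.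

Step 9
Reactants: 14 4-nitrophenyl (2E,6S)-8-{3-[3,4-bis(prop-2-en-1-yloxy)benzoyl]-2,4,6-trihydroxy-5-(3-methylbut-2-en-1-yl)phenyl}-7,7-dimethyl-6-(prop-1-en-2-yl)oct-2-enoate
Product: 16 methyl (5S,6S,12S)-spiro ester [ring C closed between C5 and C6; dearomatised ring A with C9=O, C1(prenyl)=C2(OH), C3(aroyl)=C4(OH); C6 carries CH2CO2Me], via spiro enol lactone 15 (not isolated)
Conditions: (2S,3R)-HyperBTM (20 mol %), i-Pr2NEt (1.5 equiv), CH2Cl2 (0.005 M), 0 → 23 °C; then MeOH, DMAP (20 mol %)
Reagents that add atoms: methanol, CO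
Why: Proposed new method: the isothiourea converts the aryl enoate into an s‑cis α,β‑unsaturated acyl isothiouronium, the phenoxide para to the aroyl group (the only unchelated, most acidic OH) attacks through its ipso carbon C5 in a 7‑exo Michael addition on the face left open by the catalyst's phenyl group (sets 6S) through the conformer with C6–H over the ring and the acyl group beside that oxygen, and lactonisation on the same oxygen releases the catalyst and fixes the spiro centre as 5S with loss of aromaticity; the closest known reaction is the isothiourea‑catalysed Michael addition–lactonisation of 1,3‑dicarbonyls and naphthols with α,β‑unsaturated acyl ammonium species, here made intramolecular and dearomatising, and methanolysis of the activated enol lactone then gives the stable ester.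

Step 10
Reactants: 16 methyl (5S,6S,12S)-spiro ester
Product: 17 methyl (5S,6S,7S,12S)-7-prenyl spiro ester [as 16 with a 3-methylbut-2-en-1-yl group on the ester α‑carbon C7]
Conditions: LDA (3.3 equiv), THF/DMPU, −78 °C; prenyl bromide (1.05 equiv), −78 → −40 °C
Reagents that add atoms: prenyl bromide, CC(C)=CCBr
Why: in the trianion the ester enolate is the last‑formed and most reactive site, and it is alkylated on the face anti to the quaternary spiro carbon with C6–H eclipsing the enolate (A(1,3) strain control), which gives 7S, the endo orientation in the final bicycle.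

Step 11
Reactants: 17 methyl (5S,6S,7S,12S)-7-prenyl spiro ester
Product: 18 (5S,6S,7S,12S)-spiro tertiary alcohol [as 17 with the CO2Me group converted into C8(OH)Me2]
Conditions: MeMgBr (8 equiv), CeCl3 (8 equiv), THF, −78 → 0 °C
Reagents that add atoms: methylmagnesium bromide, C[Mg]Br
Why: double addition of the weakly basic methylcerium reagent to the ester installs both C8 methyl groups without enolising C7, while the triketone unit and aryl ketone are protected in situ as their enolates.

Step 12
Reactants: 18 (5S,6S,7S,12S)-spiro tertiary alcohol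
Product: 19 (1S,5S,6S,7S,12S)-3-[3,4-bis(prop-2-en-1-yloxy)benzoyl] tetracycle [the target with both catechol OH groups as allyl ethers]
Conditions: HCO2H, 23 °C, 2 h
Reagents that add atoms: none
Why: biomimetic cationic cyclisation (SN1 ionisation to the C8 tertiary cation and C‑alkylation by the prenyl‑bearing enol carbon C1) closes ring B stereospecifically; C1 can only be 1S because the bridge must form on the C6 side of ring A, any O‑alkylated enol ether re‑ionises under these conditions, and the cis‑fused ring C forces the boat‑like closure that leaves the C7 prenyl endo.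

Step 13
Reactants: 19 (1S,5S,6S,7S,12S)-3-[3,4-bis(prop-2-en-1-yloxy)benzoyl] tetracycle
Product: 20 CNP0140614.2, (1S,5S,6S,7S,12S)-3-(3,4-dihydroxybenzoyl)-4-hydroxy-8,8,11,11-tetramethyl-1,7-bis(3-methylbut-2-en-1-yl)-12-(prop-1-en-2-yl) ring‑C‑fused bicyclo[3.3.1]non-3-ene-2,9-dione
Conditions: Pd(PPh3)4 (5 mol %), morpholine (10 equiv), THF, 23 °C
Reagents that add atoms: none
Why: Tsuji–Trost deallylation transfers both O‑allyl groups to morpholine under neutral conditions that leave the C‑prenyl groups, the isopropenyl group and the enolised triketone intact.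

## Compound list

1 | 3,4-dihydroxybenzonitrile | N#Cc1ccc(O)c(O)c1 | starting material
2 | 3,4-bis(prop-2-en-1-yloxy)benzonitrile | N#Cc1ccc(OCC=C)c(OCC=C)c1 | intermediate
3 | benzene-1,3,5-triol (phloroglucinol) | Oc1cc(O)cc(O)c1 | starting material
4 | [3,4-bis(prop-2-en-1-yloxy)phenyl](2,4,6-trihydroxyphenyl)methaniminium chloride | [NH2+]=C(c1ccc(OCC=C)c(OCC=C)c1)c1c(O)cc(O)cc1O.[Cl-] | intermediate
5 | [3,4-bis(prop-2-en-1-yloxy)phenyl](2,4,6-trihydroxyphenyl)methanone | O=C(c1ccc(OCC=C)c(OCC=C)c1)c1c(O)cc(O)cc1O | intermediate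
6 | [3,4-bis(prop-2-en-1-yloxy)phenyl][2,4,6-trihydroxy-3-(3-methylbut-2-en-1-yl)phenyl]methanone | O=C(c1ccc(OCC=C)c(OCC=C)c1)c1c(O)cc(O)c(CC=C(C)C)c1O | intermediate
7 | 2-methylcyclohex-2-en-1-one | CC1=CCCCC1=O | starting material
8 | bromomagnesium (3S)-2-methyl-3-(prop-1-en-2-yl)cyclohex-1-en-1-olate | C=C(C)[C@@H]1CCCC(O[Mg]Br)=C1C | intermediate
9 | (3S)-2,2-dimethyl-3-(prop-1-en-2-yl)cyclohexan-1-one | C=C(C)[C@@H]1CCCC(=O)C1(C)C | intermediate
10 | (3S)-6-hydroxy-2,2-dimethyl-3-(prop-1-en-2-yl)cyclohexan-1-one (both C6 epimers) | C=C(C)[C@@H]1CCC(O)C(=O)C1(C)C | intermediate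
11 | (4S)-3,3-dimethyl-4-(prop-1-en-2-yl)cyclohexane-1,2-diol (diastereomer mixture) | C=C(C)[C@@H]1CCC(O)C(O)C1(C)C | intermediate
12 | (3S)-2,2-dimethyl-3-(prop-1-en-2-yl)hexanedial | C=C(C)[C@H](CCC=O)C(C)(C)C=O | intermediate
13 | 4-nitrophenyl (2E,6S)-7,7-dimethyl-8-oxo-6-(prop-1-en-2-yl)oct-2-enoate | C=C(C)[C@H](CC/C=C/C(=O)Oc1ccc(cc1)[N+](=O)[O-])C(C)(C)C=O | intermediate
14 | 4-nitrophenyl (2E,6S)-8-{3-[3,4-bis(prop-2-en-1-yloxy)benzoyl]-2,4,6-trihydroxy-5-(3-methylbut-2-en-1-yl)phenyl}-7,7-dimethyl-6-(prop-1-en-2-yl)oct-2-enoate | O=C(c1ccc(OCC=C)c(OCC=C)c1)c1c(O)c(CC(C)(C)[C@@H](CC/C=C/C(=O)Oc2ccc(cc2)[N+](=O)[O-])C(C)=C)c(O)c(CC=C(C)C)c1O | intermediate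
15 | (5S,6S,12S)-spiro enol δ-lactone: ring C closed between C5 and C6; lactone C6–C7H2–C8(=O)–O–C9 on the enol oxygen of C9=C1(prenyl); ring A also has C2=O, C3 aroyl, C4–OH | C=C(C)[C@@H]1CC[C@H]2CC(=O)OC3=C(CC=C(C)C)C(=O)C(C(=O)c4ccc(OCC=C)c(OCC=C)c4)=C(O)[C@]23CC1(C)C | intermediate
16 | methyl (5S,6S,12S)-spiro ester: cycloheptane ring C spiro at C5 to the dearomatised ring A (C9=O, C1(prenyl)=C2–OH, C3(aroyl)=C4–OH); C6 carries CH2CO2Me | C=C(C)[C@@H]1CC[C@@H](CC(=O)OC)[C@]2(CC1(C)C)C(=O)C(CC=C(C)C)=C(O)C(C(=O)c3ccc(OCC=C)c(OCC=C)c3)=C2O | intermediate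
17 | methyl (5S,6S,7S,12S)-7-prenyl spiro ester: as 16 with a 3-methylbut-2-en-1-yl group on C7 | C=C(C)[C@@H]1CC[C@@H]([C@H](CC=C(C)C)C(=O)OC)[C@]2(CC1(C)C)C(=O)C(CC=C(C)C)=C(O)C(C(=O)c3ccc(OCC=C)c(OCC=C)c3)=C2O | intermediate
18 | (5S,6S,7S,12S)-spiro tertiary alcohol: as 17 with C8 = C(OH)(CH3)2 | C=C(C)[C@@H]1CC[C@@H]([C@H](CC=C(C)C)C(C)(C)O)[C@]2(CC1(C)C)C(=O)C(CC=C(C)C)=C(O)C(C(=O)c3ccc(OCC=C)c(OCC=C)c3)=C2O | intermediate
19 | (1S,5S,6S,7S,12S)-3',4'-di-O-allyl ether of the target | C=C(C)[C@@H]1CC[C@H]2[C@H](CC=C(C)C)C(C)(C)[C@]3(CC=C(C)C)C(=O)C(C(=O)c4ccc(OCC=C)c(OCC=C)c4)=C(O)[C@@]2(CC1(C)C)C3=O | intermediate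
20 | CNP0140614.2, (1S,5S,6S,7S,12S) | C=C(C)[C@@H]1CC[C@H]2[C@H](CC=C(C)C)C(C)(C)[C@]3(CC=C(C)C)C(=O)C(C(=O)c4ccc(O)c(O)c4)=C(O)[C@@]2(CC1(C)C)C3=O | target

## Count and risks

Total step count: 13. Longest linear sequence: 10 steps (7 → 9 → 10 → 12 → 13 → 14 → 16 → 17 → 18 → 19 → 20, steps 4–13).

Steps most likely to fail:

Step 9 (ring size, choice of oxygen, and C5/C6 control all rest on one new catalytic event). The fallback sets out from 12 and 6 and comes back at 15. The unhindered aldehyde of 12 is converted into its dimethyl acetal, (3S)-6,6-dimethoxy-2,2-dimethyl-3-(prop-1-en-2-yl)hexanal F2 (HC(OMe)3, MeOH, cat. acid). Reductive alkylation of 6 with F2 as in step 8 gives the acetal‑armed arene F3, and mild aqueous acid frees the aldehyde F4. Knoevenagel condensation of F4 with Meldrum's acid gives the alkylidene Meldrum's acid F5, a far stronger acceptor. F5 undergoes uncatalysed dearomatising Michael addition at C5, lactonisation on the oxygen para to the aroyl group and loss of acetone and carbon dioxide to give lactone 15, which is methanolysed to 16 as before. Stereocontrol is then substrate‑based only, and diastereomers are separated at 16.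

Step 12 (O‑ versus C‑alkylation, survival of the second isopropenyl group, boat‑like closure). The fallback sets out from 18 and comes back at 19. 18 is dehydrated with the Burgess reagent to the isopropenyl compound F6. Ring B is then closed by a Conia‑ene‑type intramolecular hydroalkylation of the C1 enol carbon onto the 1,1‑disubstituted alkene (Ph3PAuCl/AgOTf, toluene, 50 °C), which gives Markovnikov C1–C8 bond formation without a free carbocation.

Step 4 (enantioselectivity of an alkenyl Grignard addition to an α‑substituted enone). The fallback sets out from 7 and comes back at 9. Rhodium‑catalysed Hayashi–Miyaura addition of potassium isopropenyltrifluoroborate ([Rh(cod)Cl]2, (R)-BINAP, toluene/H2O, 100 °C) gives (3R)-2-methyl-3-(prop-1-en-2-yl)cyclohexan-1-one F1 (same spatial arrangement at the isopropenyl carbon as in 9, mixture at C2). The thermodynamic, more substituted enolate of F1 (KH, THF) is then methylated with MeI to give 9.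

## Further compounds

F1 | step 4 | (3R)-2-methyl-3-(prop-1-en-2-yl)cyclohexan-1-one (C2 epimers) | C=C(C)[C@@H]1CCCC(=O)C1C
F2 | step 9 | (3S)-6,6-dimethoxy-2,2-dimethyl-3-(prop-1-en-2-yl)hexanal | C=C(C)[C@H](CCC(OC)OC)C(C)(C)C=O
F3 | step 9 | [3,4-bis(prop-2-en-1-yloxy)phenyl]{3-[(3S)-6,6-dimethoxy-2,2-dimethyl-3-(prop-1-en-2-yl)hexyl]-2,4,6-trihydroxy-5-(3-methylbut-2-en-1-yl)phenyl}methanone | O=C(c1ccc(OCC=C)c(OCC=C)c1)c1c(O)c(CC(C)(C)[C@@H](CCC(OC)OC)C(C)=C)c(O)c(CC=C(C)C)c1O
F4 | step 9 | (4S)-6-{3-[3,4-bis(prop-2-en-1-yloxy)benzoyl]-2,4,6-trihydroxy-5-(3-methylbut-2-en-1-yl)phenyl}-5,5-dimethyl-4-(prop-1-en-2-yl)hexanal | O=C(c1ccc(OCC=C)c(OCC=C)c1)c1c(O)c(CC(C)(C)[C@@H](CCC=O)C(C)=C)c(O)c(CC=C(C)C)c1O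
F5 | step 9 | 5-[(4S)-6-{3-[3,4-bis(prop-2-en-1-yloxy)benzoyl]-2,4,6-trihydroxy-5-(3-methylbut-2-en-1-yl)phenyl}-5,5-dimethyl-4-(prop-1-en-2-yl)hexylidene]-2,2-dimethyl-1,3-dioxane-4,6-dione | O=C(c1ccc(OCC=C)c(OCC=C)c1)c1c(O)c(CC(C)(C)[C@@H](CCC=C2C(=O)OC(C)(C)OC2=O)C(C)=C)c(O)c(CC=C(C)C)c1O
F6 | step 12 | (5S,6S,7S,12S)-spiro diene: 18 with the C8 carbinol dehydrated to an isopropenyl group | C=C(C)[C@@H]1CC[C@@H]([C@H](CC=C(C)C)C(C)=C)[C@]2(CC1(C)C)C(=O)C(CC=C(C)C)=C(O)C(C(=O)c3ccc(OCC=C)c(OCC=C)c3)=C2O
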